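A direct plan would carry both methyl centres in an open chain, for example the anti-2,4-dimethyl alcohol A1, and lengthen it two carbons at a time to the tetraenoate A2.
It would then close both rings at once by a thermal intramolecular Diels–Alder reaction to ester A3 and saponify.
Weak point 1, the chain building: every two-carbon extension would cost an oxidation, an olefination and a reduction, with a silyl group put on and taken off, so about fifteen linear steps would pass before any ring exists.
Weak point 2, the second methyl centre: it would be set by a catalyst-controlled high-pressure hydrogenation of a trisubstituted allylic alcohol, remote from the first centre and without help from the substrate.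
Weak point 3, the ring closure: one thermal event would have to fix four ring stereocentres, including the quaternary C4, with only the two tether methyls choosing the diene face and the exo mode, and it would depend on the geometric purity of an isomerisation-prone (Z)-trisubstituted dienophile.

Retrosynthetic overview
Ring B (C3a–C4–C5–C6–C7–C7a) has its quaternary C4 next to C3a and "para" to the sp2 carbon C7. This invites an intermolecular Diels–Alder reaction of a 2-silyloxy diene C6=C7–C7a=C3a with 2-ethylacrolein (C4=C5), forming C3a–C4 and C5–C6.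
Ring A (C1–C2–C3–C3a–C7a) is made first, by aldol condensation of a chain cut from (R)-citronellic acid, whose C1–C6 become C7, C7a, C1, C2, C3 and C3a; its stereocentre becomes C1 and is the only source of chirality.
After the cycloaddition, C7a is set by enolate protonation, C3 by hydrogenation of a methylidene group, and C5 by cuprate addition to the ring B enone, which also delivers the enol triflate that takes the C7 ethyl group.
The design needs no polyene chain, no protecting-group traffic and no reagent-controlled stereocentre.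

Key step: step 6

Remark: atom numbers (C1–C3, C3a, C4–C7, C7a) follow the indene numbering of the target; (R)-(+)-citronellic acid of high enantiomeric purity is assumed to be commercial.

Step 1
Reactants: 1 (R)-citronellic acid [(3R)-3,7-dimethyloct-6-enoic acid]
Product: 2 (4R)-4,8-dimethylnon-7-en-2-one
Conditions: MeLi (2.2 equiv), Et2O, 0 °C to rt; poured into cold aq. HCl
Reagents that add atoms: methyllithium, [Li]C
Why: Addition of MeLi to the lithium carboxylate gives a dilithium gem-diolate that collapses to the methyl ketone only on work-up (ketone synthesis from a carboxylic acid and an organolithium), and the stereocentre is not touched.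

Step 2
Reactants: 2 (4R)-4,8-dimethylnon-7-en-2-one
Product: 4 (4R)-4-methyl-6-oxoheptanal, via secondary ozonide 3 (not isolated)
Conditions: O3, CH2Cl2, −78 °C; then Me2S, −78 °C to rt
Reagents that add atoms: ozone, [O-][O+]=O
Why: Ozonolysis with reductive work-up cleaves the trisubstituted alkene to the aldehyde and acetone, while the ketone and the stereocentre are inert.

Step 3
Reactants: 4 (4R)-4-methyl-6-oxoheptanal
Product: 5 (4R)-4-methyl-2-methylidene-6-oxoheptanal
Conditions: dimethyl(methylidene)ammonium iodide (1.5 equiv), Et3N (2 equiv), CH2Cl2, rt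
Reagents that add atoms: dimethyl(methylidene)ammonium iodide, C=[N+](C)C.[I-]
Why: Mannich reaction of the aldehyde, which enolises faster than the ketone, followed by β-elimination of dimethylamine gives the α-methylene aldehyde (α-methylenation); the new carbon is the future C3 methyl group.

Step 4
Reactants: 5 (4R)-4-methyl-2-methylidene-6-oxoheptanal
Product: 6 1-[(5R)-5-methyl-3-methylidenecyclopent-1-en-1-yl]ethan-1-one
Conditions: dibenzylammonium trifluoroacetate (0.3 equiv), toluene, 50 °C
Reagents that add atoms: none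
Why: Intramolecular aldol condensation closes ring A (5-exo attack of the ketone α-methylene on the aldehyde); the aldehyde has no α-hydrogen left and can only be the acceptor, so only the acetylcyclopentene can form.

Step 5
Reactants: 6 1-[(5R)-5-methyl-3-methylidenecyclopent-1-en-1-yl]ethan-1-one
Product: 7 triisopropyl({1-[(5R)-5-methyl-3-methylidenecyclopent-1-en-1-yl]ethenyl}oxy)silane
Conditions: i-Pr3SiOTf (1.2 equiv), Et3N (2 equiv), CH2Cl2, 0 °C; used at once
Reagents that add atoms: triisopropylsilyl trifluoromethanesulfonate, CC(C)[Si](OS(=O)(=O)C(F)(F)F)(C(C)C)C(C)C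
Why: Soft enolisation (O-silylation, then deprotonation of the acetyl methyl group, the only acidic position) gives the 2-silyloxy diene without strong base.

Step 6
Reactants: 7 triisopropyl({1-[(5R)-5-methyl-3-methylidenecyclopent-1-en-1-yl]ethenyl}oxy)silane; 8 2-ethylacrolein (2-methylidenebutanal)
Product: 9 (1R,3aR,4S)-4-ethyl-1-methyl-3-methylidene-7-{[tri(propan-2-yl)silyl]oxy}-2,3,3a,4,5,6-hexahydro-1H-indene-4-carbaldehyde
Conditions: 8 (3 equiv), Me2AlCl (0.5 equiv), CH2Cl2, −78 to −40 °C; Et3N quench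
Reagents that add atoms: none
Why: Lewis-acid-catalysed normal-demand Diels–Alder reaction of the s-cis 2-silyloxy diene C6=C7–C7a=C3a of 7 with the Me2AlCl-bound enal 8; the closest known type is the catalysed cycloaddition of 2-silyloxybutadienes and 1-(1-silyloxyvinyl)cycloalkenes with α-substituted acroleins. Ring B closes as a [4+2] onto the existing ring A by forming C3a–C4 and C5–C6, and no bond of ring A is made. The C7 silyloxy group makes C6 the nucleophilic terminus, which bonds to the unsubstituted β-carbon of 8, so the formyl-bearing carbon becomes the quaternary C4 next to C3a. C3a is set by the diene face: the enal should add anti to the C1 methyl group, the only stereocentre of 7, which stands over one face of the flat diene. C4 is set relative to C3a by the endo position of the formyl group (ethyl exo), which places CHO cis to C3 as in the target. The step needs addition to C=C and not to C=O, and endo and facial selectivity: the C3 methylidene diene unit is locked s-trans and cannot react, the triisopropylsilyl ether survives the Lewis acid, and the s-cis diene at low temperature favours concerted cycloaddition over aldol-type attack.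

Step 7
Reactants: 9 (1R,3aR,4S)-4-ethyl-1-methyl-3-methylidene-7-{[tri(propan-2-yl)silyl]oxy}-2,3,3a,4,5,6-hexahydro-1H-indene-4-carbaldehyde
Product: 10 (1R,3aS,4S,7aR)-4-ethyl-1-methyl-3-methylidene-7-oxooctahydro-1H-indene-4-carbaldehyde
Conditions: Bu4NF (1.1 equiv), AcOH (1.5 equiv), THF, −40 to 0 °C
Reagents that add atoms: none
Why: Fluoride cleaves the O–Si bond and the enolate is C-protonated under kinetic control (desilylation–protonation of a silyl enol ether); the proton should enter C7a axially, anti to the pseudoaxial C3a–H and away from the neighbouring C1 methyl group, which gives the trans ring fusion, and the buffer prevents later equilibration.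

Step 8
Reactants: 10 (1R,3aS,4S,7aR)-4-ethyl-1-methyl-3-methylidene-7-oxooctahydro-1H-indene-4-carbaldehyde; 11 methyl 2-(triphenyl-λ5-phosphanylidene)propanoate
Product: 12 methyl (2E)-3-[(1R,3aS,4R,7aR)-4-ethyl-1-methyl-3-methylidene-7-oxooctahydro-1H-inden-4-yl]-2-methylprop-2-enoate
Conditions: 11 (2 equiv), toluene, 90 °C
Reagents that add atoms: none
Why: Wittig reaction of the stabilised ylide takes the aldehyde and not the ketone and gives the (E)-trisubstituted enoate; the ylide is too weak a base to epimerise C7a.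

Step 9
Reactants: 12 methyl (2E)-3-[(1R,3aS,4R,7aR)-4-ethyl-1-methyl-3-methylidene-7-oxooctahydro-1H-inden-4-yl]-2-methylprop-2-enoate
Product: 13 methyl (2E)-3-[(1R,3R,3aR,4S,7aR)-4-ethyl-1,3-dimethyl-7-oxooctahydro-1H-inden-4-yl]-2-methylprop-2-enoate
Conditions: H2 (1 atm), RhCl(PPh3)3 (5 mol %), benzene, rt
Reagents that add atoms: none
Why: Homogeneous hydrogenation with RhCl(PPh3)3 reduces only the 1,1-disubstituted exocyclic alkene and should deliver hydrogen to C3 from the face opposite the axial C4 alkenyl chain, so that the new methyl group is cis to C4 and trans to the C1 methyl group.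

Step 10
Reactants: 13 methyl (2E)-3-[(1R,3R,3aR,4S,7aR)-4-ethyl-1,3-dimethyl-7-oxooctahydro-1H-inden-4-yl]-2-methylprop-2-enoate
Product: 15 methyl (2E)-3-[(1R,3R,3aR,4S,7aR)-4-ethyl-1,3-dimethyl-7-oxo-2,3,3a,4,7,7a-hexahydro-1H-inden-4-yl]-2-methylprop-2-enoate, via kinetic lithium enolate 14 (not isolated)
Conditions: LiN(i-Pr)2 (1.1 equiv), THF, −78 °C; then N-tert-butylbenzenesulfinimidoyl chloride (1.2 equiv), −78 °C
Reagents that add atoms: none
Why: Kinetic deprotonation takes the C6 methylene and not the C7a methine, and Mukaiyama dehydrogenation (S-sulfenylation of the enolate and syn elimination at low temperature) gives the C5=C6 enone without touching C7a.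

Step 11
Reactants: 15 methyl (2E)-3-[(1R,3R,3aR,4S,7aR)-4-ethyl-1,3-dimethyl-7-oxo-2,3,3a,4,7,7a-hexahydro-1H-inden-4-yl]-2-methylprop-2-enoate
Product: 17 methyl (2E)-3-[(1R,3R,3aR,4S,5S,7aR)-4-ethyl-1,3-dimethyl-5-phenyl-7-{[(trifluoromethyl)sulfonyl]oxy}-2,3,3a,4,5,7a-hexahydro-1H-inden-4-yl]-2-methylprop-2-enoate, via lithium enolate 16 (not isolated)
Conditions: Ph2CuLi (1.5 equiv), Et2O/THF, −78 to −40 °C; then PhNTf2 (2 equiv), −40 °C to rt
Reagents that add atoms: lithium diphenylcuprate, [Li+].c1ccccc1[Cu-]c1ccccc1; N-phenylbis(trifluoromethanesulfonimide), O=S(=O)(N(c1ccccc1)S(=O)(=O)C(F)(F)F)C(F)(F)F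
Why: Conjugate addition of the cuprate should occur axially at C5, anti to the axial C4 side chain of the rigid trans-fused enone, so that phenyl ends cis to the C4 ethyl group, and O-triflation of the regiodefined enolate gives the C6=C7 enol triflate (conjugate addition–enolate trapping).

Step 12
Reactants: 17 methyl (2E)-3-[(1R,3R,3aR,4S,5S,7aR)-4-ethyl-1,3-dimethyl-5-phenyl-7-{[(trifluoromethyl)sulfonyl]oxy}-2,3,3a,4,5,7a-hexahydro-1H-inden-4-yl]-2-methylprop-2-enoate
Product: 18 methyl (2E)-3-[(1R,3R,3aR,4S,5S,7aR)-4,7-diethyl-1,3-dimethyl-5-phenyl-2,3,3a,4,5,7a-hexahydro-1H-inden-4-yl]-2-methylprop-2-enoate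
Conditions: Et2Zn (1.5 equiv), Pd(dppf)Cl2 (5 mol %), THF, 50 °C
Reagents that add atoms: diethylzinc, CC[Zn]CC
Why: Negishi coupling of the enol triflate installs the C7 ethyl group with the double bond fixed at C6=C7; the bidentate ligand favours reductive elimination over β-hydride elimination and the ester is tolerated.

Step 13
Reactants: 18 methyl (2E)-3-[(1R,3R,3aR,4S,5S,7aR)-4,7-diethyl-1,3-dimethyl-5-phenyl-2,3,3a,4,5,7a-hexahydro-1H-inden-4-yl]-2-methylprop-2-enoate
Product: 19 (2E)-3-[(1R,3R,3aR,4S,5S,7aR)-4,7-diethyl-1,3-dimethyl-5-phenyl-2,3,3a,4,5,7a-hexahydro-1H-inden-4-yl]-2-methylprop-2-enoic acid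
Conditions: LiOH·H2O, THF/MeOH/H2O, 50 °C; then 1 M HCl
Reagents that add atoms: lithium hydroxide, [Li+].[OH-]
Why: Saponification of the conjugated ester cannot epimerise any centre (none is α to the carbonyl group) and leaves the (E)-alkene intact.

Compound list
1 | (R)-citronellic acid, (3R)-3,7-dimethyloct-6-enoic acid | C[C@H](CCC=C(C)C)CC(=O)O | starting material
2 | (4R)-4,8-dimethylnon-7-en-2-one | CC(=O)C[C@H](C)CCC=C(C)C | intermediate
3 | 3,3-dimethyl-5-[(3R)-3-methyl-5-oxohexyl]-1,2,4-trioxolane (secondary ozonide, either epimer at the ring carbon) | CC(=O)C[C@H](C)CCC1OOC(C)(C)O1 | intermediate (not isolated)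
4 | (4R)-4-methyl-6-oxoheptanal | CC(=O)C[C@H](C)CCC=O | intermediate
5 | (4R)-4-methyl-2-methylidene-6-oxoheptanal | CC(=O)C[C@H](C)CC(=C)C=O | intermediate
6 | 1-[(5R)-5-methyl-3-methylidenecyclopent-1-en-1-yl]ethan-1-one | CC(=O)C1=CC(=C)C[C@H]1C | intermediate
7 | triisopropyl({1-[(5R)-5-methyl-3-methylidenecyclopent-1-en-1-yl]ethenyl}oxy)silane | C=C(O[Si](C(C)C)(C(C)C)C(C)C)C1=CC(=C)C[C@H]1C | intermediate
8 | 2-ethylacrolein (2-methylidenebutanal) | CCC(=C)C=O | starting material
9 | (1R,3aR,4S)-4-ethyl-1-methyl-3-methylidene-7-{[tri(propan-2-yl)silyl]oxy}-2,3,3a,4,5,6-hexahydro-1H-indene-4-carbaldehyde | CC(C)[Si](C(C)C)(C(C)C)OC1=C2[C@H](C)CC(=C)[C@H]2[C@@](CC)(C=O)CC1 | intermediate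
10 | (1R,3aS,4S,7aR)-4-ethyl-1-methyl-3-methylidene-7-oxooctahydro-1H-indene-4-carbaldehyde | O=C1CC[C@@](C=O)(CC)[C@H]2[C@H]1[C@H](C)CC2=C | intermediate
11 | methyl 2-(triphenyl-λ5-phosphanylidene)propanoate | COC(=O)C(C)=P(c1ccccc1)(c1ccccc1)c1ccccc1 | starting material
12 | methyl (2E)-3-[(1R,3aS,4R,7aR)-4-ethyl-1-methyl-3-methylidene-7-oxooctahydro-1H-inden-4-yl]-2-methylprop-2-enoate | O=C1CC[C@@](/C=C(\C)C(=O)OC)(CC)[C@H]2[C@H]1[C@H](C)CC2=C | intermediate
13 | methyl (2E)-3-[(1R,3R,3aR,4S,7aR)-4-ethyl-1,3-dimethyl-7-oxooctahydro-1H-inden-4-yl]-2-methylprop-2-enoate | O=C1CC[C@@](/C=C(\C)C(=O)OC)(CC)[C@H]2[C@H]1[C@H](C)C[C@H]2C | intermediate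
14 | lithium (1R,3R,3aR,4S,7aR)-4-ethyl-4-[(1E)-3-methoxy-2-methyl-3-oxoprop-1-en-1-yl]-1,3-dimethyl-2,3,3a,4,5,7a-hexahydro-1H-inden-7-olate | [Li+].[O-]C1=CC[C@@](/C=C(\C)C(=O)OC)(CC)[C@H]2[C@H]1[C@H](C)C[C@H]2C | intermediate (not isolated)
15 | methyl (2E)-3-[(1R,3R,3aR,4S,7aR)-4-ethyl-1,3-dimethyl-7-oxo-2,3,3a,4,7,7a-hexahydro-1H-inden-4-yl]-2-methylprop-2-enoate | O=C1C=C[C@@](/C=C(\C)C(=O)OC)(CC)[C@H]2[C@H]1[C@H](C)C[C@H]2C | intermediate
16 | lithium (1R,3R,3aR,4S,5S,7aR)-4-ethyl-4-[(1E)-3-methoxy-2-methyl-3-oxoprop-1-en-1-yl]-1,3-dimethyl-5-phenyl-2,3,3a,4,5,7a-hexahydro-1H-inden-7-olate | [Li+].[O-]C1=C[C@@H](c2ccccc2)[C@@](/C=C(\C)C(=O)OC)(CC)[C@H]2[C@H]1[C@H](C)C[C@H]2C | intermediate (not isolated)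
17 | methyl (2E)-3-[(1R,3R,3aR,4S,5S,7aR)-4-ethyl-1,3-dimethyl-5-phenyl-7-{[(trifluoromethyl)sulfonyl]oxy}-2,3,3a,4,5,7a-hexahydro-1H-inden-4-yl]-2-methylprop-2-enoate | O=S(=O)(OC1=C[C@@H](c2ccccc2)[C@@](/C=C(\C)C(=O)OC)(CC)[C@H]2[C@H]1[C@H](C)C[C@H]2C)C(F)(F)F | intermediate
18 | methyl (2E)-3-[(1R,3R,3aR,4S,5S,7aR)-4,7-diethyl-1,3-dimethyl-5-phenyl-2,3,3a,4,5,7a-hexahydro-1H-inden-4-yl]-2-methylprop-2-enoate | CCC1=C[C@@H](c2ccccc2)[C@@](/C=C(\C)C(=O)OC)(CC)[C@H]2[C@H]1[C@H](C)C[C@H]2C | intermediate
19 | (2E)-3-[(1R,3R,3aR,4S,5S,7aR)-4,7-diethyl-1,3-dimethyl-5-phenyl-2,3,3a,4,5,7a-hexahydro-1H-inden-4-yl]-2-methylprop-2-enoic acid | CCC1=C[C@@H](c2ccccc2)[C@@](/C=C(\C)C(=O)O)(CC)[C@H]2[C@H]1[C@H](C)C[C@H]2C | target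

Total step count: 13. Longest linear sequence: 13 steps (1 to 19; 8 and 11 are commercial).

Steps most likely to fail

Step 6. The cycloaddition may stall at the crowded C3a terminus, divert to aldol-type attack at the formyl group, or discriminate poorly between the endo/exo modes or the diene faces. The fallback sets out from 6 and comes back at 10. The kinetic lithium dienolate of 6 (LiN(SiMe3)2, THF, −78 °C) would add through C6 to methyl 2-methylidenebutanoate, and the ester enolate so formed would close onto C3a in a second Michael addition (anionic double Michael annulation). After buffered protonation this should give methyl (1R,3aS,4S,7aR)-4-ethyl-1-methyl-3-methylidene-7-oxooctahydro-1H-indene-4-carboxylate F1. LiAlH4 would reduce both carbonyl groups to (1R,3aS,4S,7aR)-4-ethyl-4-(hydroxymethyl)-1-methyl-3-methylideneoctahydro-1H-inden-7-ol F2 (either C7 epimer), and Dess–Martin periodinane would return keto aldehyde 10.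

Step 7. Protonation at C7a may show poor facial selectivity, or C7a may later epimerise towards the cis-fused ketone; a rough conformational estimate does not clearly favour the trans epimer at equilibrium, so the step relies on kinetic control. The fallback sets out from 9 and comes back at 12, and moves the control from the substrate to a catalyst. Wittig reaction of 9 with 11 (toluene, 90 °C) would first give methyl (2E)-3-[(1R,3aS,4R)-4-ethyl-1-methyl-3-methylidene-7-{[tri(propan-2-yl)silyl]oxy}-2,3,3a,4,5,6-hexahydro-1H-inden-4-yl]-2-methylprop-2-enoate F3. Bu4N[Ph3SiF2] and allyl chloroformate would convert it into the allyl enol carbonate methyl (2E)-3-[(1R,3aS,4R)-4-ethyl-1-methyl-3-methylidene-7-{[(prop-2-en-1-yloxy)carbonyl]oxy}-2,3,3a,4,5,6-hexahydro-1H-inden-4-yl]-2-methylprop-2-enoate F4. Pd(OAc)2 with the matching enantiomer of t-Bu-PHOX and HCO2H would then carry out a decarboxylative protonation, in which the chiral palladium enolate chooses the face at C7a, to give 12.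

Step 9. Hydrogen delivery to the exocyclic alkene may not discriminate well between the face under the C4 side chain and the face near the C1 methyl group. The fallback sets out from 12 and comes back at 13. The bulkier 9-borabicyclo[3.3.1]nonane (THF, 0 °C; the ketone reacts far more slowly), then NaBO3·4H2O, should give methyl (2E)-3-[(1R,3R,3aR,4S,7aR)-4-ethyl-3-(hydroxymethyl)-1-methyl-7-oxooctahydro-1H-inden-4-yl]-2-methylprop-2-enoate F5. I2, PPh3 and imidazole would give methyl (2E)-3-[(1R,3R,3aS,4S,7aR)-4-ethyl-3-(iodomethyl)-1-methyl-7-oxooctahydro-1H-inden-4-yl]-2-methylprop-2-enoate F6, and Bu3SnH with AIBN (benzene, 80 °C) would reduce the iodide to 13.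

Further compounds
F1 | step 6 | methyl (1R,3aS,4S,7aR)-4-ethyl-1-methyl-3-methylidene-7-oxooctahydro-1H-indene-4-carboxylate | O=C1CC[C@@](C(=O)OC)(CC)[C@H]2[C@H]1[C@H](C)CC2=C
F2 | step 6 | (1R,3aS,4S,7aR)-4-ethyl-4-(hydroxymethyl)-1-methyl-3-methylideneoctahydro-1H-inden-7-ol (either C7 epimer) | OC1CC[C@@](CO)(CC)[C@H]2[C@H]1[C@H](C)CC2=C
F3 | step 7 | methyl (2E)-3-[(1R,3aS,4R)-4-ethyl-1-methyl-3-methylidene-7-{[tri(propan-2-yl)silyl]oxy}-2,3,3a,4,5,6-hexahydro-1H-inden-4-yl]-2-methylprop-2-enoate | CC(C)[Si](C(C)C)(C(C)C)OC1=C2[C@H](C)CC(=C)[C@H]2[C@@](CC)(/C=C(\C)C(=O)OC)CC1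
F4 | step 7 | methyl (2E)-3-[(1R,3aS,4R)-4-ethyl-1-methyl-3-methylidene-7-{[(prop-2-en-1-yloxy)carbonyl]oxy}-2,3,3a,4,5,6-hexahydro-1H-inden-4-yl]-2-methylprop-2-enoate | C=CCOC(=O)OC1=C2[C@H](C)CC(=C)[C@H]2[C@@](CC)(/C=C(\C)C(=O)OC)CC1
F5 | step 9 | methyl (2E)-3-[(1R,3R,3aR,4S,7aR)-4-ethyl-3-(hydroxymethyl)-1-methyl-7-oxooctahydro-1H-inden-4-yl]-2-methylprop-2-enoate | O=C1CC[C@@](/C=C(\C)C(=O)OC)(CC)[C@H]2[C@H]1[C@H](C)C[C@H]2CO
F6 | step 9 | methyl (2E)-3-[(1R,3R,3aS,4S,7aR)-4-ethyl-3-(iodomethyl)-1-methyl-7-oxooctahydro-1H-inden-4-yl]-2-methylprop-2-enoate | O=C1CC[C@@](/C=C(\C)C(=O)OC)(CC)[C@H]2[C@H]1[C@H](C)C[C@H]2CI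
A1 | direct plan | (2R,4R)-5-[(tert-butyldiphenylsilyl)oxy]-2,4-dimethylpentan-1-ol | OC[C@H](C)C[C@@H](C)CO[Si](c1ccccc1)(c1ccccc1)C(C)(C)C
A2 | direct plan | ethyl (2E,4Z,6R,8R,9E,11E)-4,10-diethyl-2,6,8-trimethyl-12-phenyldodeca-2,4,9,11-tetraenoate | CCOC(=O)/C(C)=C/C(CC)=C\[C@H](C)C[C@@H](C)/C=C(CC)/C=C/c1ccccc1
A3 | direct plan | ethyl (2E)-3-[(1R,3R,3aR,4S,5S,7aR)-4,7-diethyl-1,3-dimethyl-5-phenyl-2,3,3a,4,5,7a-hexahydro-1H-inden-4-yl]-2-methylprop-2-enoate | CCC1=C[C@@H](c2ccccc2)[C@@](/C=C(\C)C(=O)OCC)(CC)[C@H]2[C@H]1[C@H](C)C[C@H]2C
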